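**Retrosynthetic overview**
1. Target ⇐ enol O-acetylation ⇐ dihydropyran ring F by acid-mediated decarboxylative cyclodehydration of a spiro-γ-butyrolactone onto a vinylogous acid (C–O).
2. Azepanone ring E and the bridgehead carbinolamine ⇐ key hydrative aza-Michael cyclization of a cyclic ketimine onto a tethered isopropenyl ketone (N–C and C–O bonds).
3. Isopropenyl ketone ⇐ Weinreb amide; seven-membered ring D ⇐ vinylogous Dieckmann; rings A (cyclopentenone) and B (cyclohexene) ⇐ Knoevenagel / imine–enamine aldol cascade of an oxamide-derived 2,4-dioxo amide.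
4. Linear precursor ⇐ quaternary 3-acetyl-1-pyrroline (ring C) + 2-acetylbutyrolactone (α-bromo ketone alkylation) + N,N′-dimethoxy-N,N′-dimethyloxamide (Claisen).
5. Ring C ⇐ asymmetric Michael addition of pentane-2,4-dione to a nitroalkene, reductive C–N cyclization, anti-selective C-methylation; ring order C → A → B → D → E → F.

Assumption: the target is taken exactly as the given SMILES; keto/enol tautomers are drawn in one form, and the spiro-lactone carbon is carried as both epimers until it is destroyed in step 12.

**Step 1**
Reactants: 1 methyl 4-oxobutanoate; 2 nitromethane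
Product: 4 methyl (E)-5-nitropent-4-enoate, via nitro aldol 3 (not isolated)
Conditions: 2 (5 equiv), KOtBu (5 mol %), THF/t-BuOH, 0 °C; then MsCl, Et3N, CH2Cl2, −10 to 0 °C
Reagents that add atoms: none
Why: Henry (nitroaldol) reaction followed by mesylation and E1cB elimination gives the conjugated (E)-nitroalkene.

**Step 2**
Reactants: 4 methyl (E)-5-nitropent-4-enoate; 5 pentane-2,4-dione
Product: 6 methyl (4S)-5-acetyl-4-(nitromethyl)-6-oxoheptanoate
Conditions: squaramide organocatalyst 3-{[3,5-bis(trifluoromethyl)benzyl]amino}-4-[(9-deoxy-epi-cinchona-alkaloid-9-yl)amino]cyclobut-3-ene-1,2-dione (2 mol %; quinidine- or quinine-derived pseudoenantiomer selected for 4S), CH2Cl2, rt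
Reagents that add atoms: none
Why: Enantioselective Michael addition under bifunctional squaramide catalysis, in which the squaramide N–H bonds bind the nitro group and the quinuclidine deprotonates the diketone, so the enol attacks one face of the nitroalkene and sets the (S) centre that becomes the ring CH.

**Step 3**
Reactants: 6 methyl (4S)-5-acetyl-4-(nitromethyl)-6-oxoheptanoate
Product: 8 methyl 3-[(3S)-4-acetyl-5-methyl-2,3-dihydro-1H-pyrrol-3-yl]propanoate, via amino diketone 7 (not isolated)
Conditions: H2 (4 bar), Raney Ni, MeOH, rt
Reagents that add atoms: none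
Why: Nitro hydrogenation gives the primary amine, which condenses 5-exo with one of the two equivalent acetyl groups to the vinylogous amide (enaminone), a C–N ring closure that outpaces lactamization with the remote ester.

**Step 4**
Reactants: 8 methyl 3-[(3S)-4-acetyl-5-methyl-2,3-dihydro-1H-pyrrol-3-yl]propanoate
Product: 10 methyl 3-[(3S,4R)-4-acetyl-4,5-dimethyl-3,4-dihydro-2H-pyrrol-3-yl]propanoate, via pyrrolinium iodide 9 (not isolated)
Conditions: MeI (5 equiv), MeCN, 60 °C (sealed); then aq. NaHCO3
Reagents that add atoms: iodomethane, CI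
Why: Stork-type C-alkylation of the NH-enaminone at its nucleophilic α-carbon, with MeI approaching the ring face anti to the neighbouring CH2CH2CO2Me chain so that the new quaternary centre carries methyl trans to the chain (cis to the ring H), the product staying N-protonated (9) and therefore safe from N-methylation.

**Step 5**
Reactants: 10 methyl 3-[(3S,4R)-4-acetyl-4,5-dimethyl-3,4-dihydro-2H-pyrrol-3-yl]propanoate
Product: 12 methyl 3-[(3S,4R)-4-(bromoacetyl)-4,5-dimethyl-3,4-dihydro-2H-pyrrol-3-yl]propanoate, via silyl enol ether 11 (not isolated)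
Conditions: LiN(iPr)2 (1.05 equiv), Me3SiCl (in situ quench), THF, −78 °C; then NBS, −78 to 0 °C
Reagents that add atoms: N-bromosuccinimide, O=C1CCC(=O)N1Br
Why: Kinetic enolization of the methyl ketone (more acidic than the imine methyl and the ester CH2) with in situ silylation, then electrophilic bromination of the silyl enol ether, gives the α-bromo ketone.

**Step 6**
Reactants: 12 methyl 3-[(3S,4R)-4-(bromoacetyl)-4,5-dimethyl-3,4-dihydro-2H-pyrrol-3-yl]propanoate; 13 2-acetylbutyrolactone
Product: 14 methyl 3-[(3S,4R)-4-[(3-acetyl-2-oxooxolan-3-yl)acetyl]-4,5-dimethyl-3,4-dihydro-2H-pyrrol-3-yl]propanoate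
Conditions: K2CO3 (1.5 equiv), acetone, rt
Reagents that add atoms: none
Why: SN2 C-alkylation of the β-keto lactone enolate by the α-bromo ketone (acetoacetic-ester-type alkylation) builds the 1,4-diketone, the new quaternary lactone carbon forming as both epimers, which converge in step 12.

**Step 7**
Reactants: 14 methyl 3-[(3S,4R)-4-[(3-acetyl-2-oxooxolan-3-yl)acetyl]-4,5-dimethyl-3,4-dihydro-2H-pyrrol-3-yl]propanoate; 15 N,N′-dimethoxy-N,N′-dimethyloxamide
Product: 16 methyl 3-[(3S,4R)-4-[(3-{4-[methoxy(methyl)amino]-3,4-dioxobutanoyl}-2-oxooxolan-3-yl)acetyl]-4,5-dimethyl-3,4-dihydro-2H-pyrrol-3-yl]propanoate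
Conditions: LiN(iPr)2 (1.1 equiv), THF, −78 °C; then 15, −78 to −20 °C; AcOH quench
Reagents that add atoms: none
Why: Crossed Claisen condensation in which the kinetic lithium enolate of the unhindered methyl ketone acylates once on the oxamide, the chelated tetrahedral adduct preventing over-addition.

**Step 8**
Reactants: 16 the 2,4-dioxo Weinreb amide
Product: 18 tricyclic hydroxy imine (rings A/B/C; see list), via ene-dione 17 (not isolated)
Conditions: pyrrolidine (20 mol %), AcOH (20 mol %), toluene, 4 Å MS, 60 °C
Reagents that add atoms: none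
Why: Intramolecular Knoevenagel condensation of the enolized 1,3-diketone onto the only ketone within five-ring reach gives ene-dione 17, whose activated 2-oxoamide ketone is attacked by the enamine tautomer of the 2-methyl-1-pyrroline (imine–enamine aldol, six-ring closure); the carbinol centre forms reversibly with the acyl group held pseudo-axial by A(1,2) strain, and the epimer with that group syn to nitrogen (drawn) is the one consumed in step 11.

**Step 9**
Reactants: 18 tricyclic hydroxy imine
Product: 19 tetracyclic enol (ring D closed; see list)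
Conditions: KOtBu (3 equiv), THF, 0 °C to rt; AcOH quench
Reagents that add atoms: none
Why: Vinylogous Dieckmann condensation in which the γ-CH2 of the cyclopentenone dienolate (the α′-carbon is the spiro centre and the α-carbon is fully substituted, so no other ring site can give a stabilized product) acylates the methyl ester to close the seven-membered ring, driven by formation of the vinylogous 1,3-diketonate.

**Step 10**
Reactants: 19 tetracyclic enol; 20 isopropenylmagnesium bromide
Product: 21 tetracyclic isopropenyl ketone (see list)
Conditions: 20 (4 equiv), THF, −40 to −10 °C; cold pH 7 phosphate buffer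
Reagents that add atoms: none
Why: Weinreb ketone synthesis in which two equivalents of Grignard reagent first deprotonate the enol and the tertiary alcohol (masking both ring carbonyls as a magnesium diketonate), the chelated N-methoxy-N-methylamide then accepts one isopropenyl group, and the hindered spiro-lactone is left untouched at low temperature.

**Step 11**
Reactants: 21 tetracyclic isopropenyl ketone
Product: 22 spiro-lactone cage (ring E closed; bridgehead carbinolamine; see list)
Conditions: (PhO)2P(O)OH (10 mol %), H2O (20 equiv), MeCN, 40 °C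
Reagents that add atoms: water, O
Why: Proposed new method: a hydrative aza-Michael cyclization in which the phosphoric acid reversibly hydrates the hindered cyclic ketimine to its carbinolamine, whose secondary N–H adds 7-endo to the H-bond-activated isopropenyl ketone (N–C bond, azepanone ring), the resulting bridgehead carbinolamine being unable to revert to an iminium ion or enamine without violating Bredt's rule and therefore acting as the thermodynamic sink; the cage dictates the carbinolamine configuration (OH cis to the angular methyl), drains the reversibly formed carbinol epimers through the one with the acyl group syn to nitrogen, and lets the α-methyl centre equilibrate by enolization to the expected pseudo-equatorial (R) epimer; the closest known reaction types are the acid-mediated conjugate addition of 1-pyrroline nitrogen to vinyl ketones (aza-annulation) and pseudobase formation from cyclic iminium salts.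

**Step 12**
Reactants: 22 spiro-lactone cage
Product: 23 O-deacetyl target (fulvenol; ring F closed)
Conditions: TsOH·H2O (2 equiv), 1,4-dioxane/H2O (5:1), 70 °C
Reagents that add atoms: none
Why: Acid-catalysed lactone hydrolysis, β-keto acid decarboxylation (which erases the spiro stereocentre) and cyclodehydration of the freed primary alcohol onto the vinylogous acid carbon give the six-membered enol ether (C–O bond) under thermodynamic control, the N-protonated bridgehead carbinolamine surviving because it cannot ionize to an iminium ion.

**Step 13**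
Reactants: 23 O-deacetyl target
Product: 24 CNP0309418.1
Conditions: Ac2O (1.2 equiv), Et3N, CH2Cl2, −20 °C
Reagents that add atoms: acetic anhydride, CC(=O)OC(C)=O
Why: O-acylation of the cyclopentadienide-type enolate formed by removing the only acidic C–H (α to the ring ketone) gives the fulvenyl enol acetate, the two hindered tertiary alcohols not reacting at −20 °C without an acyl-transfer catalyst.

**Compound list**
1 | methyl 4-oxobutanoate | COC(=O)CCC=O | starting material
2 | nitromethane | C[N+](=O)[O-] | starting material
3 | methyl 4-hydroxy-5-nitropentanoate (racemic nitro aldol, not isolated) | COC(=O)CCC(O)C[N+](=O)[O-] | intermediate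
4 | methyl (E)-5-nitropent-4-enoate | COC(=O)CC/C=C/[N+](=O)[O-] | intermediate
5 | pentane-2,4-dione | CC(=O)CC(C)=O | starting material
6 | methyl (4S)-5-acetyl-4-(nitromethyl)-6-oxoheptanoate | [O-][N+](=O)C[C@@H](CCC(=O)OC)C(C(C)=O)C(C)=O | intermediate
7 | methyl (4S)-5-acetyl-4-(aminomethyl)-6-oxoheptanoate (not isolated) | NC[C@@H](CCC(=O)OC)C(C(C)=O)C(C)=O | intermediate
8 | methyl 3-[(3S)-4-acetyl-5-methyl-2,3-dihydro-1H-pyrrol-3-yl]propanoate | N1C[C@@H](CCC(=O)OC)C(C(C)=O)=C1C | intermediate
9 | (3S,4R)-4-acetyl-3-(3-methoxy-3-oxopropyl)-4,5-dimethyl-3,4-dihydro-2H-pyrrol-1-ium iodide (not isolated) | CC1=[NH+]C[C@@H](CCC(=O)OC)[C@@]1(C)C(C)=O.[I-] | intermediate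
10 | methyl 3-[(3S,4R)-4-acetyl-4,5-dimethyl-3,4-dihydro-2H-pyrrol-3-yl]propanoate | CC1=NC[C@@H](CCC(=O)OC)[C@@]1(C)C(C)=O | intermediate
11 | methyl 3-[(3S,4R)-4,5-dimethyl-4-[1-(trimethylsilyloxy)ethenyl]-3,4-dihydro-2H-pyrrol-3-yl]propanoate (not isolated) | CC1=NC[C@@H](CCC(=O)OC)[C@@]1(C)C(=C)O[Si](C)(C)C | intermediate
12 | methyl 3-[(3S,4R)-4-(bromoacetyl)-4,5-dimethyl-3,4-dihydro-2H-pyrrol-3-yl]propanoate | CC1=NC[C@@H](CCC(=O)OC)[C@@]1(C)C(=O)CBr | intermediate
13 | 2-acetylbutyrolactone (3-acetyloxolan-2-one) | CC(=O)C1CCOC1=O | starting material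
14 | methyl 3-[(3S,4R)-4-[(3-acetyl-2-oxooxolan-3-yl)acetyl]-4,5-dimethyl-3,4-dihydro-2H-pyrrol-3-yl]propanoate (both epimers at the lactone α-carbon) | CC1=NC[C@@H](CCC(=O)OC)[C@@]1(C)C(=O)CC1(C(C)=O)CCOC1=O | intermediate
15 | N,N′-dimethoxy-N,N′-dimethyloxamide | CON(C)C(=O)C(=O)N(C)OC | starting material
16 | methyl 3-[(3S,4R)-4-[(3-{4-[methoxy(methyl)amino]-3,4-dioxobutanoyl}-2-oxooxolan-3-yl)acetyl]-4,5-dimethyl-3,4-dihydro-2H-pyrrol-3-yl]propanoate (enolized 1,3-diketone; both lactone epimers) | CC1=NC[C@@H](CCC(=O)OC)[C@@]1(C)C(=O)CC1(CCOC1=O)C(=O)CC(=O)C(=O)N(C)OC | intermediate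
17 | methyl 3-[(3S,4S)-4-(7-{[methoxy(methyl)amino](oxo)acetyl}-1,6-dioxo-2-oxaspiro[4.4]non-7-en-8-yl)-4,5-dimethyl-3,4-dihydro-2H-pyrrol-3-yl]propanoate (ene-dione, not isolated) | CC1=NC[C@@H](CCC(=O)OC)[C@@]1(C)C1=C(C(=O)C(=O)N(C)OC)C(=O)C2(C1)CCOC2=O | intermediate
18 | tricyclic hydroxy imine: ring A cyclopent-2-enone spiro-fused at its α′-carbon to the γ-butyrolactone; ring B cyclohexene fused on the enone C=C; ring C 1-pyrroline fused to ring B through its C=N carbon and the angular-methyl carbon; the ring B carbinol carbon carries OH and C(=O)N(OMe)Me; the pyrroline CH carries CH2CH2CO2Me (carbinol epimers interconvert; productive epimer drawn) | O=C1C2(CCOC2=O)CC2=C1[C@@](O)(C(=O)N(C)OC)CC1=NC[C@@H](CCC(=O)OC)[C@@]21C | intermediate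
19 | tetracyclic enol: as 18 but the former ester carbon is bonded to the ring A CH2 carbon (seven-membered ring D), drawn as the conjugated enol (vinylogous acid) | O=C1C2(CCOC2=O)C3=C(O)CC[C@@H]4CN=C5C[C@](O)(C(=O)N(C)OC)C1=C3[C@]45C | intermediate
20 | isopropenylmagnesium bromide | CC(=C)[Mg]Br | starting material
21 | tetracyclic isopropenyl ketone: as 19 with C(=O)C(CH3)=CH2 in place of the Weinreb amide | O=C1C2(CCOC2=O)C3=C(O)CC[C@@H]4CN=C5C[C@](O)(C(=O)C(C)=C)C1=C3[C@]45C | intermediate
22 | spiro-lactone cage: as 21 after N–CH2 bond formation and hydration; azepan-4-one ring E (N–CH2–CH(CH3)–C(=O)–C(OH)) bridges nitrogen and the ring B carbinol carbon; bridgehead carbinolamine N–C(OH) with OH cis to the angular methyl | O=C1C2(CCOC2=O)C3=C(O)CC[C@@H]4CN5C[C@@H](C)C(=O)[C@@]6(O)C[C@]5(O)[C@]4(C)C3=C16 | intermediate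
23 | O-deacetyl target, drawn as the 1-hydroxyfulvene tautomer (in equilibrium with the ring ketone form) | OC1=C2CCOC3=C2C2=C1[C@]1(O)C[C@@]4(O)N(C[C@@H](CC3)[C@@]24C)C[C@@H](C)C1=O | intermediate
24 | CNP0309418.1 | CC(=O)OC1=C2CCOC3=C2C2=C1[C@]1(O)C[C@@]4(O)N(C[C@@H](CC3)[C@@]24C)C[C@@H](C)C1=O | target

**Totals**
Total step count: 13. Longest linear sequence: 13 steps (from 1).

**Steps most likely to fail**

Step 9 (vinylogous Dieckmann). Seven-membered Claisen closures are slow, and the tertiary alkoxide can undergo retro-aldol or transesterification with the spiro-lactone before the ring closes. The fallback sets out from 18 and comes back at 19. Me3SnOH (1,2-dichloroethane, 70 °C) cleaves only the unhindered methyl ester to the carboxylic acid F1. 1,1′-Carbonyldiimidazole (THF, rt) converts it into the acyl imidazolide F2. LiN(SiMe3)2 (3 equiv, THF, −78 °C) then effects the γ-C-acylation with this activated acyl donor at low temperature, giving 19. N-acylation of the imine is not a concern because it would create a bridgehead amide.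

Step 11 (proposed hydrative aza-Michael). Hydration of a hindered ketimine is unfavourable and the 7-endo addition may be slow. The β-hydroxy imine can dehydrate under acid. Retro-aldol followed by aldol at the isopropenyl ketone carbonyl would give a constitutional isomer. The α-methyl epimer ratio is not assured. The fallback uses known chemistry only, sets out from 21 and comes back at 22. Me3SiI (from Me3SiCl/NaI, MeCN, −40 °C, methanolic work-up) adds iodide to the enone to give the β-iodo ketone F3. On warming in MeCN without base the imine nitrogen is alkylated intramolecularly (Menshutkin-type N-alkylation of a 1-pyrroline, 7-exo-tet) to the cyclic iminium iodide F4. Aqueous NaHCO3 converts this salt into its pseudobase, the carbinolamine 22. The C–N bond is thus made by SN2 displacement instead of conjugate addition.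

Step 12 (decarboxylative pyran closure on the cage). Hot acid may trigger retro-Mannich opening of the β-amino ketone. The primary alcohol may also close onto the ring ketone (five-membered enol ether) instead of the seven-ring carbonyl. The fallback sets out from 22 and comes back at 23. LiI (3 equiv, pyridine, 100 °C) opens the lactone at its O–CH2 carbon (Krapcho-type dealkoxycarbonylation), and the β-keto carboxylate loses CO2 to give the 2-iodoethyl enol F5. Its vinylogous-acid oxygen then closes the pyran by 6-exo-tet O-alkylation (Williamson) to 23. The competing spirocyclopropane from C-alkylation is reopened by iodide.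

**Further compounds**
F1 | step 9 | carboxylic acid from selective methyl ester cleavage of 18 | O=C1C2(CCOC2=O)CC2=C1[C@@](O)(C(=O)N(C)OC)CC1=NC[C@@H](CCC(=O)O)[C@@]21C
F2 | step 9 | acyl imidazolide of F1 | O=C1C2(CCOC2=O)CC2=C1[C@@](O)(C(=O)N(C)OC)CC1=NC[C@@H](CCC(=O)n3ccnc3)[C@@]21C
F3 | step 11 | β-iodo ketone from 21 (both epimers at the CH(CH3) carbon) | O=C1C2(CCOC2=O)C3=C(O)CC[C@@H]4CN=C5C[C@](O)(C(=O)C(C)CI)C1=C3[C@]45C
F4 | step 11 | cyclic iminium iodide (drawn as the epimer that leads to 22) | O=C1C2(CCOC2=O)C3=C(O)CC[C@@H]4C[N+]5=C6C[C@](O)(C(=O)[C@H](C)C5)C1=C3[C@]46C.[I-]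
F5 | step 12 | 2-iodoethyl enol from 22 (either epimer at the CH bearing the iodoethyl group) | O=C1C(CCI)C2=C(O)CC[C@@H]3CN4C[C@@H](C)C(=O)[C@@]5(O)C[C@]4(O)[C@]3(C)C2=C15
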